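**Assumption (one line):** the Cu-catalysed conjugate addition of MeMgBr to 3-allylcyclopentenone gives the quaternary centre in high ee, and the face anti to the angular methyl controls the later epoxidation, enolate protonation and iPr addition.

## Retrosynthetic overview
1. Fertidin (15) comes from selective anisoylation of the secondary C1-OH of the diol 13 (jaeschkeanadiol).
2. The tertiary carbinol in 13 comes from iPr–M addition to the C9 ketone of the trans-fused hydroxy-ketone 11. Attack is from the α-face, anti to the angular methyl.
3. The C1-OH and C10-H of 11 come from epoxidation of the bicyclic enone 9 followed by SmI2 opening.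
4. Enone 9 comes from dehydration of the RCM product 8, which forms the seven-membered ring (C3=C4).
5. The five-membered ring is made first: Cu-catalysed asymmetric conjugate addition of Me to 3-allylcyclopentenone sets the quaternary C6, and the enolate is trapped at C10 by an aldol with 3-methylbut-3-enal. The seven-membered ring is closed second.

## Route

**Step 1**
Reactants: 1 (3-ethoxycyclopent-2-en-1-one), 2 (allylmagnesium bromide)
Product: 3 (3-allylcyclopent-2-en-1-one)
Conditions: 2, THF, 0 °C; then 1 M HCl, rt
Reagents that add atoms: allylmagnesium bromide, C=CC[Mg]Br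
Why: 1,2-Addition to the vinylogous ester followed by acid hydrolysis and transposition (Stork–Danheiser) gives the β-allyl enone; no stereocentre is formed.

**Step 2**
Reactants: 4 (3-methylbut-3-en-1-ol)
Product: 5 (3-methylbut-3-enal)
Conditions: Dess–Martin periodinane, NaHCO3, CH2Cl2, 0 °C; use the cold solution immediately
Reagents that add atoms: none
Why: Mild oxidation of a primary alcohol to the aldehyde, which is the C1–C3 fragment; no stereocentre is formed.

**Step 3**
Reactants: 3, 6 (methylmagnesium bromide), 5
Product: 7 ((3R)-3-allyl-2-(1-hydroxy-3-methylbut-3-en-1-yl)-3-methylcyclopentan-1-one, as a mixture at C2 and C1′)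
Conditions: 6 (1.05 equiv), CuBr·SMe2 (5 mol%), chiral ferrocenyl diphosphine (Josiphos-type, 6 mol%), t-BuOMe, −78 °C; then 5, −78 → −20 °C
Reagents that add atoms: methylmagnesium bromide, C[Mg]Br
Why: Asymmetric conjugate addition (ACA) of Me to the β,β-disubstituted enone sets the quaternary C6 through ligand face control. The resulting enolate is regiospecifically at C10, so the aldol occurs at that carbon, and the aldol centres are left undefined because step 5 erases them.

**Step 4**
Reactants: 7
Product: 8 ((8aR)-4-hydroxy-6,8a-dimethyl-1,2,4,5,8,8a-hexahydroazulen-3(3aH)-one, C3a/C4 epimers)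
Conditions: Hoveyda–Grubbs II (7 mol%), toluene, 0.003 M, 60 °C
Reagents that add atoms: none (ethylene is lost)
Why: Ring-closing metathesis of the terminal allyl group with the 1,1-disubstituted methallyl group gives the trisubstituted cycloheptene C3=C4, closing the seven-membered ring without touching C6.

**Step 5**
Reactants: 8
Product: 9 ((8aR)-6,8a-dimethyl-1,2,5,8-tetrahydroazulen-3(8aH)-one, the bicyclic dienone)
Conditions: MsCl, Et3N, CH2Cl2, 0 °C; then DBU, rt
Reagents that add atoms: none (the mesylate is eliminated)
Why: Mesylation then E1cB elimination converts both diastereomers of the aldol to one conjugated enone C10=C1. The ring enforces the required alkene geometry, and only the C6 centre remains.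

**Step 6**
Reactants: 9
Product: 10 (3a,4-epoxy ketone, α-epoxide)
Conditions: 30% aq. H2O2, 1 M NaOH, MeOH, 0 °C
Reagents that add atoms: hydrogen peroxide, OO
Why: Weitz–Scheffer nucleophilic epoxidation, with HOO⁻ adding at C1 from the face anti to the angular methyl, sets the C1–O configuration. The electron-rich C3=C4 alkene is untouched.

**Step 7**
Reactants: 10
Product: 11 ((3aS,4S,8aR)-4-hydroxy-6,8a-dimethyl-1,2,4,5,8,8a-hexahydroazulen-3(3aH)-one)
Conditions: SmI2 (2.5 equiv), THF/MeOH, −78 °C
Reagents that add atoms: none (hydrogen only, from MeOH)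
Why: Reductive opening of the α,β-epoxy ketone breaks the C10–O bond, keeps C1–OH, and the Sm-enolate is protonated at C10 from the α-face. This gives H10 α, the trans ring fusion, and the β-hydroxy ketone.

**Step 8**
Reactants: 11, 12 (isopropylmagnesium chloride)
Product: 13 ((3R,3aS,4S,8aR)-6,8a-dimethyl-3-(propan-2-yl)-1,2,3,3a,4,5,8,8a-octahydroazulene-3,4-diol)
Conditions: 12·LiCl (3 equiv), anhydrous CeCl3 (3 equiv), THF, −78 → 0 °C
Reagents that add atoms: isopropylmagnesium chloride, CC(C)[Mg]Cl
Why: Organocerium-type 1,2-addition to the C9 ketone from the α-face, which is hindered by neither the β-angular methyl nor C10-H. This puts iPr α and OH β, and Ce(III) suppresses enolisation and reduction.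

**Step 9**
Reactants: 13, 14 (4-methoxybenzoyl chloride)
Product: 15 (fertidin)
Conditions: 14 (1.5 equiv), Et3N, DMAP (cat.), CH2Cl2, 0 °C → rt
Reagents that add atoms: 4-methoxybenzoyl chloride, COc1ccc(cc1)C(=O)Cl
Why: Acylation of the unhindered secondary C1-OH, with the tertiary C9-OH untouched; all stereocentres are already set.

## Compound list
1 | 3-ethoxycyclopent-2-en-1-one | CCOC1=CC(=O)CC1 | starting material
2 | allylmagnesium bromide | C=CC[Mg]Br | starting material
3 | 3-allylcyclopent-2-en-1-one | C=CCC1=CC(=O)CC1 | intermediate
4 | 3-methylbut-3-en-1-ol | C=C(C)CCO | starting material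
5 | 3-methylbut-3-enal | C=C(C)CC=O | intermediate
6 | methylmagnesium bromide | C[Mg]Br | starting material
7 | (3R)-3-allyl-2-(1-hydroxy-3-methylbut-3-en-1-yl)-3-methylcyclopentan-1-one | C=CC[C@@]1(C)CCC(=O)C1C(O)CC(C)=C | intermediate
8 | (8aR)-4-hydroxy-6,8a-dimethyl-1,2,4,5,8,8a-hexahydroazulen-3(3aH)-one (C3a/C4 mixture) | OC1CC(C)=CC[C@@]2(C)CCC(=O)C12 | intermediate
9 | (8aR)-6,8a-dimethyl-1,2,5,8-tetrahydroazulen-3(8aH)-one (dienone) | O=C1CC[C@]2(C)CC=C(C)CC=C12 | intermediate
10 | 3a,4-epoxy ketone derived from 9 (α-epoxide) | O=C1CC[C@]2(C)CC=C(C)C[C@@H]3O[C@@]132 | intermediate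
11 | (3aS,4S,8aR)-4-hydroxy-6,8a-dimethyl-1,2,4,5,8,8a-hexahydroazulen-3(3aH)-one | O[C@H]1CC(C)=CC[C@@]2(C)CCC(=O)[C@H]12 | intermediate
12 | isopropylmagnesium chloride | CC(C)[Mg]Cl | starting material
13 | (3R,3aS,4S,8aR)-jaeschkeanadiol (diol) | O[C@H]1CC(C)=CC[C@@]2(C)CC[C@@](O)(C(C)C)[C@H]12 | intermediate
14 | 4-methoxybenzoyl chloride | COc1ccc(cc1)C(=O)Cl | starting material
15 | fertidin, (3R,3aS,4S,8aR)-3-hydroxy-6,8a-dimethyl-3-(propan-2-yl)-1,2,3,3a,4,5,8,8a-octahydroazulen-4-yl 4-methoxybenzoate | COc1ccc(C(=O)O[C@H]2CC(C)=CC[C@@]3(C)CC[C@@](O)(C(C)C)[C@H]23)cc1 | target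

**Total steps:** 9 (Step 2 is a parallel branch). **Longest linear sequence:** 8 steps (1 → 3 → 7 → 8 → 9 → 10 → 11 → 13 → 15).

## Three steps most likely to fail
1. **Step 3 (Cu-ACA/aldol).** The ee may be low for a cyclopentenone, and the aldehyde may enolise.
   - Fallback: build the quaternary centre by Claisen chirality transfer. CBS-reduce 3-methylcyclopent-2-enone, do a Johnson–Claisen, then DIBAL and Wittig methylenation, then allylic oxidation to 4-allyl-4-methylcyclopent-2-enone. Use its only α′-enolate (C10) for the aldol with 5, and reduce the enone C=C after RCM.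
2. **Steps 6–7 (epoxidation face and C10 protonation).** The wrong C1 epimer or a cis ring fusion could form, and base could isomerise the bis-allylic C2–H2.
   - Fallback: carry the 1-epimeric diol through, then esterify by Mitsunobu with p-anisic acid (PPh3, DIAD). This inverts C1 and installs the anisate in one step, leaving the tertiary OH untouched. A cis-fused ketone would be equilibrated at C10 with NaOMe/MeOH.
3. **Step 8 (iPr addition).** iPrMgCl can reduce or enolise the hindered ketone, and facial selectivity may be imperfect.
   - Fallback: add isopropenylMgBr/CeCl3, which cannot reduce the ketone. Then hydrogenate the 1,1-disubstituted alkene selectively with Wilkinson's catalyst, leaving the trisubstituted ring alkene.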